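**Plan**

- Retrosynthetic cuts: C13=C14 (Wittig), C8–C9 (cross-metathesis, alkene then saturated), C6–C7 (allyl onto a C6 peroxycarbenium ion), O–C3 of the dioxane (peroxy-Michael), and the C6=CH2 bond of a methallyl butenolide (ozone supplies both peroxide oxygens). The butenolide comes from (S)-2-methylglycidol.
- Forward order: γ-lactone ring first (butenolide 7), 1,2-dioxane ring second (peroxyketal 10, one flask from 7), C6 quaternary centre third (13), side chain last.
- Enabling feature: C6 of the dioxane is a peroxide-bearing, fully substituted carbon at the ketone oxidation level, held by C5H2 on C4, the γ-carbon of the C1–C4/O lactone. As a hydroperoxyketal, its terminal oxygen lies six atoms from the butenolide β-carbon C3, so the dioxane closes onto the preformed lactone and C6 remains a ketal that can be ionised afterwards.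
- Stereochemistry: C4 from (S)-2-methylglycidol; C3 from the enforced cis ring fusion in the Michael closure; C6 from axial capture of the bicyclic peroxycarbenium ion cis to the lactone oxygen and trans to the C4 methyl; diene geometry from the E-cinnamyl reagent and iodine equilibration.

Key step: step 4

Remark: ring atoms are numbered as in the plakortolides (C1 lactone C=O, C2 CH2, C3 CH–OO, C4 C(Me)–O, C5 CH2, C6 C(Me)–OO; chain C7–C16); in the fused-ring names C6 = position 3, C4 = 4a, C3 = 7a. Compounds 9 and 10 are epimer mixtures at C6, which is harmless because both epimers give the same ion 12.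

**Step 1**
Reactants: 1 (S)-2-methylglycidol; 2 isopropenylmagnesium bromide
Product: 3 (2R)-2,4-dimethylpent-4-ene-1,2-diol
Conditions: 2 (2.5 equiv), CuI (10 mol %), THF, −30 → 0 °C; aq. NH4Cl
Reagents that add atoms: none
Why: Copper-catalysed SN2 opening of the 2,2-disubstituted epoxide at its unsubstituted CH2 by the alkenyl Grignard reagent should leave the quaternary stereocentre (future C4) untouched, the descriptor changing from S to R only through CIP priorities.

**Step 2**
Reactants: 3 (2R)-2,4-dimethylpent-4-ene-1,2-diol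
Product: 4 (2R)-2-hydroxy-2,4-dimethylpent-4-enal
Conditions: TEMPO (10 mol %), PhI(OAc)2 (1.1 equiv), CH2Cl2, rt; used crude
Reagents that add atoms: none
Why: Oxoammonium (TEMPO) oxidation should convert only the primary carbinol, since the tertiary alcohol cannot be oxidised and the quaternary α-carbon cannot epimerise.

**Step 3**
Reactants: 4 (2R)-2-hydroxy-2,4-dimethylpent-4-enal; 5 (triphenylphosphoranylidene)ketene
Product: 7 (5R)-5-methyl-5-(2-methylprop-2-en-1-yl)furan-2(5H)-one, via acyl ylide 6 (not isolated)
Conditions: PhMe, 80 °C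
Reagents that add atoms: none
Why: The tertiary hydroxyl should add across the ketene C=C of the cumulated ylide to give the stabilised acyl ylide 6, which closes by intramolecular Wittig reaction onto the aldehyde, the five-membered ring enforcing the Z-alkene of the butenolide while C4 is not involved.

**Step 4**
Reactants: 7 (5R)-5-methyl-5-(2-methylprop-2-en-1-yl)furan-2(5H)-one
Product: 10 (4aR,7aR)-3-methoxy-3,4a-dimethyltetrahydrofuro[3,2-c][1,2]dioxin-6(3H)-one (both C3 epimers), via carbonyl oxide 8 (not isolated), via hydroperoxy ketal 9 (not isolated)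
Conditions: O3, CH2Cl2/MeOH (4:1), −78 °C (Sudan III end-point); N2 purge, concentrate cold; then Et2NH (0.5 equiv), CF3CH2OH, rt
Reagents that add atoms: ozone (O=[O+][O-]); methanol (CO)
Why: Ozone should add [3+2] to the electron-rich 1,1-disubstituted alkene much faster than to the conjugated butenolide alkene, and the primary ozonide should cleave (Criegee) to formaldehyde and the more substituted carbonyl oxide 8, which methanol captures as the α-methoxy hydroperoxide 9. Diethylamine in trifluoroethanol then forms the peroxy anion, which adds to the butenolide β-carbon C3, and the lactone enolate is protonated. The closest known reactions are the ozonolysis of 2-alkyl-1-alkenes in methanol to hydroperoxyketals and the amine-mediated intramolecular conjugate addition of such hydroperoxides, and of tertiary hydroperoxides, to enoates and butenolides to give 1,2-dioxanes. The dioxane ring closes by 6-exo-trig attack of the terminal peroxide oxygen on C3 (ring O–O–C6–C5–C4–C3), the lactone ring being already present. C3 (7a) is controlled by C4 (4a): the tether leaves C4 on one face of the planar butenolide, so the oxygen can arrive only on that face and the rings are cis-fused (7aR), whereas the ketal carbon C6 forms as both epimers, which step 5 erases through the planar ion 12. The step needs chemoselective ozonolysis (secured by the electron-poor, conjugated ring alkene and the dye end-point), Criegee cleavage toward the ketone oxide (secured by the two alkyl groups on C6) and conjugate addition rather than epoxidation or butenolide isomerisation (secured by the six-membered transition state and the absence of a hydrogen on C4).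

**Step 5**
Reactants: 10 (4aR,7aR)-3-methoxy-3,4a-dimethyltetrahydrofuro[3,2-c][1,2]dioxin-6(3H)-one; 11 allyltrimethylsilane
Product: 13 (3S,4aR,7aR)-3,4a-dimethyl-3-(prop-2-en-1-yl)tetrahydrofuro[3,2-c][1,2]dioxin-6(3H)-one, via peroxycarbenium ion 12 (not isolated)
Conditions: 11 (3 equiv), SnCl4 (1.2 equiv), CH2Cl2, −78 °C; aq. NaHCO3
Reagents that add atoms: none
Why: SnCl4 should ionise the exocyclic C–OMe bond of both ketal epimers to the same bicyclic peroxycarbenium ion 12, which the allylsilane captures (Hosomi–Sakurai-type allylation of a peroxyketal); in the half-chair that keeps the C4 methyl and the C3–CH2 bond pseudo-equatorial and the lactone oxygen pseudo-axial, chair-like axial attack places the allyl group cis to the lactone oxygen and trans to the C4 methyl, which is the (3S) configuration of the target.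

**Step 6**
Reactants: 13 (3S,4aR,7aR)-3,4a-dimethyl-3-(prop-2-en-1-yl)tetrahydrofuro[3,2-c][1,2]dioxin-6(3H)-one; 14 hex-5-en-1-ol
Product: 15 (3S,4aR,7aR)-3-(7-hydroxyhept-2-en-1-yl)-3,4a-dimethyltetrahydrofuro[3,2-c][1,2]dioxin-6(3H)-one (E/Z mixture)
Conditions: 14 (4 equiv), Grubbs second-generation catalyst (5 mol %), CH2Cl2, 40 °C
Reagents that add atoms: none
Why: Cross-metathesis of the terminal allyl alkene with an excess of a second terminal alkene should extend the chain to C13, the dialkyl peroxide, lactone and free alcohol being inert to the ruthenium carbene and the alkene geometry being irrelevant.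

**Step 7**
Reactants: 15 (3S,4aR,7aR)-3-(7-hydroxyhept-2-en-1-yl)-3,4a-dimethyltetrahydrofuro[3,2-c][1,2]dioxin-6(3H)-one
Product: 16 (3S,4aR,7aR)-3-(7-hydroxyheptyl)-3,4a-dimethyltetrahydrofuro[3,2-c][1,2]dioxin-6(3H)-one
Conditions: KO2CN=NCO2K (excess), AcOH, MeOH/CH2Cl2, 0 °C → rt
Reagents that add atoms: none
Why: Diimide generated in the flask should transfer H2 concertedly to the unhindered disubstituted alkene and leave the O–O bond, the lactone and the alcohol intact, as in the classical saturation of unsaturated cyclic peroxides.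

**Step 8**
Reactants: 16 (3S,4aR,7aR)-3-(7-hydroxyheptyl)-3,4a-dimethyltetrahydrofuro[3,2-c][1,2]dioxin-6(3H)-one
Product: 17 7-[(3S,4aR,7aR)-3,4a-dimethyl-6-oxohexahydrofuro[3,2-c][1,2]dioxin-3-yl]heptanal
Conditions: Dess–Martin periodinane (1.3 equiv), NaHCO3, CH2Cl2, rt
Reagents that add atoms: none
Why: Buffered Dess–Martin oxidation should stop at the aldehyde under non-basic conditions that do not touch the peroxide or the lactone.

**Step 9**
Reactants: 17 7-[(3S,4aR,7aR)-3,4a-dimethyl-6-oxohexahydrofuro[3,2-c][1,2]dioxin-3-yl]heptanal; 18 (E)-cinnamyltriphenylphosphonium chloride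
Product: 20 plakortolide Q [(3S,4aR,7aR)-3,4a-dimethyl-3-[(7E,9E)-10-phenyldeca-7,9-dien-1-yl]tetrahydrofuro[3,2-c][1,2]dioxin-6(3H)-one], via (7Z,9E)-dienyl isomer 19 (not isolated)
Conditions: 18 (1.5 equiv), NaHMDS (1.4 equiv), THF, −78 °C; add 17, −78 → 0 °C; work-up; then I2 (5 mol %), CH2Cl2, daylight, rt
Reagents that add atoms: none
Why: Wittig olefination with the pre-formed semi-stabilised cinnamylidene ylide, which is too weakly basic to enolise the β-peroxy lactone, should form the C13=C14 bond as an E/Z mixture with the cinnamyl E-alkene retained, and catalytic iodine should then equilibrate the Z component 19 to the thermodynamically preferred (E,E)-diene.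

**Compound list**

1 | (S)-2-methylglycidol [(2S)-(2-methyloxiran-2-yl)methanol] | C[C@]1(CO)CO1 | starting material
2 | isopropenylmagnesium bromide | CC(=C)[Mg]Br | starting material
3 | (2R)-2,4-dimethylpent-4-ene-1,2-diol | CC(=C)C[C@@](CO)(C)O | intermediate
4 | (2R)-2-hydroxy-2,4-dimethylpent-4-enal | CC(=C)C[C@@](C=O)(C)O | intermediate
5 | (triphenylphosphoranylidene)ketene | O=C=C=P(c1ccccc1)(c1ccccc1)c1ccccc1 | starting material
6 | acyl ylide: (2R)-2,4-dimethyl-1-oxopent-4-en-2-yl (triphenylphosphoranylidene)acetate | CC(=C)C[C@@](C=O)(C)OC(=O)C=P(c1ccccc1)(c1ccccc1)c1ccccc1 | intermediate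
7 | (5R)-5-methyl-5-(2-methylprop-2-en-1-yl)furan-2(5H)-one | CC(=C)C[C@@]1(C)OC(=O)C=C1 | intermediate
8 | carbonyl oxide of (5R)-5-methyl-5-(2-oxopropyl)furan-2(5H)-one | CC(=[O+][O-])C[C@@]1(C)OC(=O)C=C1 | intermediate
9 | hydroperoxy ketal: (5R)-5-(2-hydroperoxy-2-methoxypropyl)-5-methylfuran-2(5H)-one (both ketal epimers) | COC(C)(OO)C[C@@]1(C)OC(=O)C=C1 | intermediate
10 | (4aR,7aR)-3-methoxy-3,4a-dimethyltetrahydrofuro[3,2-c][1,2]dioxin-6(3H)-one (both C3 epimers) | COC1(C)C[C@@]2(C)OC(=O)C[C@H]2OO1 | intermediate
11 | allyltrimethylsilane | C=CC[Si](C)(C)C | starting material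
12 | peroxycarbenium ion: (4aR,7aR)-3,4a-dimethyl-6-oxotetrahydrofuro[3,2-c][1,2]dioxin-3-ylium | C[C+]1C[C@@]2(C)OC(=O)C[C@H]2OO1 | intermediate
13 | (3S,4aR,7aR)-3,4a-dimethyl-3-(prop-2-en-1-yl)tetrahydrofuro[3,2-c][1,2]dioxin-6(3H)-one | C[C@]1(CC=C)C[C@@]2(C)OC(=O)C[C@H]2OO1 | intermediate
14 | hex-5-en-1-ol | C=CCCCCO | starting material
15 | (3S,4aR,7aR)-3-(7-hydroxyhept-2-en-1-yl)-3,4a-dimethyltetrahydrofuro[3,2-c][1,2]dioxin-6(3H)-one (E/Z mixture) | C[C@]1(CC=CCCCCO)C[C@@]2(C)OC(=O)C[C@H]2OO1 | intermediate
16 | (3S,4aR,7aR)-3-(7-hydroxyheptyl)-3,4a-dimethyltetrahydrofuro[3,2-c][1,2]dioxin-6(3H)-one | C[C@]1(CCCCCCCO)C[C@@]2(C)OC(=O)C[C@H]2OO1 | intermediate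
17 | 7-[(3S,4aR,7aR)-3,4a-dimethyl-6-oxohexahydrofuro[3,2-c][1,2]dioxin-3-yl]heptanal | C[C@]1(CCCCCCC=O)C[C@@]2(C)OC(=O)C[C@H]2OO1 | intermediate
18 | (E)-cinnamyltriphenylphosphonium chloride | [Cl-].c1ccccc1/C=C/C[P+](c1ccccc1)(c1ccccc1)c1ccccc1 | starting material
19 | (3S,4aR,7aR)-3,4a-dimethyl-3-[(7Z,9E)-10-phenyldeca-7,9-dien-1-yl]tetrahydrofuro[3,2-c][1,2]dioxin-6(3H)-one | C[C@]1(CCCCCC/C=C\C=C\c2ccccc2)C[C@@]2(C)OC(=O)C[C@H]2OO1 | intermediate
20 | plakortolide Q, (3S,4aR,7aR)-3,4a-dimethyl-3-[(7E,9E)-10-phenyldeca-7,9-dien-1-yl]tetrahydrofuro[3,2-c][1,2]dioxin-6(3H)-one | C[C@]1(CCCCCC/C=C/C=C/c2ccccc2)C[C@@]2(C)OC(=O)C[C@H]2OO1 | target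

**Totals**

Total step count: 9. Longest linear sequence: 9 steps (from 1).

**Steps most likely to fail**

Step 5. The capture of ion 12 may lose facial control, or the Lewis acid may ionise the ring C6–O bond instead of the C6–OMe bond, which would open the dioxane. The fallback gives up the peroxycarbenium ion and makes the C6–OO bond by cobalt-catalysed hydroperoxysilylation, accepting both C6 epimers and separating them. It sets out from 1. 2,3-Dibromopropene would be coupled with the Grignard reagent of (6-bromohexyloxy)(tert-butyl)dimethylsilane (CuI, THF) to give 2-bromo-9-[(tert-butyldimethylsilyl)oxy]non-1-ene F1. Its Grignard reagent would open 1 under the conditions of step 1 to (2R)-11-[(tert-butyldimethylsilyl)oxy]-2-methyl-4-methylideneundecane-1,2-diol F2, and oxidation as in step 2 would give (2R)-11-[(tert-butyldimethylsilyl)oxy]-2-hydroxy-2-methyl-4-methylideneundecanal F3. Reagent 5 would convert this through the acyl ylide F4 into (5R)-5-{9-[(tert-butyldimethylsilyl)oxy]-2-methylidenenonyl}-5-methylfuran-2(5H)-one F5. Co(thd)2, O2 and Et3SiH (Mukaiyama–Isayama conditions) should give (5R)-5-{9-[(tert-butyldimethylsilyl)oxy]-2-methyl-2-[(triethylsilyl)peroxy]nonyl}-5-methylfuran-2(5H)-one F6 as both epimers. TBAF should remove both silyl groups to give (5R)-5-(2-hydroperoxy-9-hydroxy-2-methylnonyl)-5-methylfuran-2(5H)-one F7, which would be closed with Et2NH in CF3CH2OH as in step 4. Chromatography should separate 16 from its epimer (3R,4aR,7aR)-3-(7-hydroxyheptyl)-3,4a-dimethyltetrahydrofuro[3,2-c][1,2]dioxin-6(3H)-one F8, and the route is rejoined at 16.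

Step 4. The butenolide alkene may be over-ozonised, the primary ozonide may cleave toward the ketone and formaldehyde oxide, or the hydroperoxy ketal may decompose under base before ring closure. The fallback separates carbonyl formation from peroxide formation and takes the peroxide oxygens from hydrogen peroxide. It sets out from 7. Ozonolysis in CH2Cl2 with Me2S work-up would give the methyl ketone (5R)-5-methyl-5-(2-oxopropyl)furan-2(5H)-one F9. Urea–hydrogen peroxide with catalytic Sc(OTf)3 in methanol should convert it into the hydroperoxy ketal 9, and Et2NH in CF3CH2OH would close the ring as before, so the route is rejoined at 10.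

Step 3. Addition of the hindered tertiary hydroxyl to the cumulated ylide may be sluggish, allowing the α-hydroxy aldehyde to self-condense. The fallback forms the alkene intermolecularly and lactonises afterwards. It sets out from 4. Methyl (triphenylphosphoranylidene)acetate in methanol at 0 °C (Z-selective Wittig reaction of an α-oxygenated aldehyde) should give methyl (2Z,4R)-4-hydroxy-4,6-dimethylhepta-2,6-dienoate F10, which would lactonise with catalytic TsOH in CH2Cl2, and the route is rejoined at 7.

**Further compounds**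

F1 | step 5 | 2-bromo-9-[(tert-butyldimethylsilyl)oxy]non-1-ene | C=C(Br)CCCCCCCO[Si](C)(C)C(C)(C)C
F2 | step 5 | (2R)-11-[(tert-butyldimethylsilyl)oxy]-2-methyl-4-methylideneundecane-1,2-diol | C=C(CCCCCCCO[Si](C)(C)C(C)(C)C)C[C@@](CO)(C)O
F3 | step 5 | (2R)-11-[(tert-butyldimethylsilyl)oxy]-2-hydroxy-2-methyl-4-methylideneundecanal | C=C(CCCCCCCO[Si](C)(C)C(C)(C)C)C[C@@](C=O)(C)O
F4 | step 5 | acyl ylide: (2R)-11-[(tert-butyldimethylsilyl)oxy]-2-methyl-4-methylidene-1-oxoundecan-2-yl (triphenylphosphoranylidene)acetate | C=C(CCCCCCCO[Si](C)(C)C(C)(C)C)C[C@@](C=O)(C)OC(=O)C=P(c1ccccc1)(c1ccccc1)c1ccccc1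
F5 | step 5 | (5R)-5-{9-[(tert-butyldimethylsilyl)oxy]-2-methylidenenonyl}-5-methylfuran-2(5H)-one | C=C(CCCCCCCO[Si](C)(C)C(C)(C)C)C[C@@]1(C)OC(=O)C=C1
F6 | step 5 | (5R)-5-{9-[(tert-butyldimethylsilyl)oxy]-2-methyl-2-[(triethylsilyl)peroxy]nonyl}-5-methylfuran-2(5H)-one (both epimers) | CC(CCCCCCCO[Si](C)(C)C(C)(C)C)(OO[Si](CC)(CC)CC)C[C@@]1(C)OC(=O)C=C1
F7 | step 5 | (5R)-5-(2-hydroperoxy-9-hydroxy-2-methylnonyl)-5-methylfuran-2(5H)-one (both epimers) | CC(CCCCCCCO)(OO)C[C@@]1(C)OC(=O)C=C1
F8 | step 5 | (3R,4aR,7aR)-3-(7-hydroxyheptyl)-3,4a-dimethyltetrahydrofuro[3,2-c][1,2]dioxin-6(3H)-one | C[C@@]1(CCCCCCCO)C[C@@]2(C)OC(=O)C[C@H]2OO1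
F9 | step 4 | (5R)-5-methyl-5-(2-oxopropyl)furan-2(5H)-one | CC(=O)C[C@@]1(C)OC(=O)C=C1
F10 | step 3 | methyl (2Z,4R)-4-hydroxy-4,6-dimethylhepta-2,6-dienoate | CC(=C)C[C@@](/C=C\C(=O)OC)(C)O
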